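(The runs stem from a simulated flask with made-up constants; scatter was added.)

Do not read the excess off single readings of right-handed product: in gamma they run from 0% to 4%, with a scatter of 2 percentage points.

common to all: left-handed substrate 20 mM; right-handed substrate 20 mM; free catalyst 8.9 mol%

| run | reagent | added ligand | remark | time |
|---|---|---|---|---|
| epsilon | 0.60 equiv | 2.8 mM | run made earlier |  |
| delta | 0.90 equiv | 2.8 mM | run made earlier |  |
| gamma | 1.2 equiv | 1.4 mM | run made earlier |  |
| flask | 1.20 equiv | 2.8 mM |  | 15 min |

- epsilon (time / min: left-handed product / %, right-handed product / %, left-handed substrate / %): 0.833: 21, 0, 31; 2.50: 25, 0, 27; 4.00: 26, 0, 25; 6.00: 26, 0, 26; 10.0: 20, 2, 27; 12.0: 28, 0, 26; 15.0: 23, 0, 23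
- delta (time / min: left-handed product / %, right-handed product / %, left-handed substrate / %): 1.33: 29, 2, 18; 2.00: 29, 4, 20; 3.00: 35, 4, 19; 4.00: 31, 2, 18; 6.00: 32, 3, 15; 10.0: 31, 2, 16; 15.0: 32, 2, 20
- gamma (time / min: left-handed product / %, right-handed product / %, left-handed substrate / %): 1.33: 37, 0, 12; 4.00: 38, 0, 13; 8.00: 38, 3, 13; 10.0: 37, 3, 9; 15.0: 36, 4, 14

(scatter of a reading: 2 percentage points)

- free catalyst is single-handed; left-handed substrate and right-handed substrate are mirror images of each other, charged as a racemate, each of them at the stated concentration
- an excess is below zero if the other one leads

* excess of left-handed product over right-handed product in the product at 20 s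
* excess of left-handed product over right-handed product in the product at 15 min
* part of the left-handed substrate and right-handed substrate charged together that has reacted at 15 min

Start from the symmetric case. A catalyst blind to handedness takes both mirror substrates alike, so the logarithms of their fractions left stand in a ratio of one and the excess is zero. Measure the flask from that zero, using averages over the plateaus of delta and gamma and leaving out epsilon, whose right-handed product lies within the scatter.

Gamma leaves fractions 0.244 of left-handed and 0.960 of right-handed substrate. Delta leaves 0.360 and 0.946. Singly, delta reads 18.4 and gamma 34.6, so pool them into one reading: 25.2. This selectivity factor, the logarithm of the fraction of left-handed substrate left over that of right-handed substrate, gives an excess of 92.4% in the first product.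

Assume the flask stops at gamma's 0.244. Then 0.945 of right-handed substrate remains, the excess is 86.4% and the conversion 40.6%. That is worth having, so charge 1.20 equiv of reagent and 2.8 mM of added ligand. Delta and gamma read flat within the scatter from their first samples, so leave the time at 15 min, and sample at 20 s to test the early excess.

The forecast, near this reckoning but not equal to it, gives 94%, 86% and 40.5%, holding that “the flask should plateau like gamma”.

The flask gives an excess of 92.0% at 20 s, an excess of 90.4% at 15 min and a conversion of 40.0%, so the charge delivers a product of high excess.

    free catalyst + left-handed substrate ⇌ catalyst intermediate A (K = 140 M⁻¹, k = 390 M⁻¹ s⁻¹)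
    free catalyst + right-handed substrate ⇌ catalyst intermediate B (K = 35.0 M⁻¹, k = 420 M⁻¹ s⁻¹)
    reagent + catalyst intermediate A → free catalyst + left-handed product (k = 68.0 M⁻¹ s⁻¹)
    reagent + catalyst intermediate B → free catalyst + right-handed product (k = 5.50 M⁻¹ s⁻¹)
    free catalyst + added ligand ⇌ idle complex, settled at all times (K = 140 M⁻¹)
    free catalyst → spent catalyst A (k = 0.0460 s⁻¹)
    2 free catalyst → spent catalyst B (k = 160 M⁻¹ s⁻¹)

With 24% of left-handed substrate left, the factor of 25.2 leaves 94.5% of right-handed substrate, and the flask keeps 96%. The main reason for the excess is the falling back of catalyst intermediate B to free catalyst and right-handed substrate: a run without that step ends at −48.4% instead of 90.4%. In the same flask with 4.80 equiv of reagent, 3.3% of the left-handed substrate charged remains, so the factor gives 87.3% of right-handed substrate and an excess of 76.8%. That neighbour computes to 82% and 69.0%.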